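## Retrosynthetic overview

1. Last disconnection: the ester C–O bond at ring C5, giving a silyl-protected C14 dienoic acid and a hydroxy-dihydropyranone carrying the side-chain acid as its tert-butyl ester; Yamaguchi esterification, then one acidic global deprotection.
2. Lactone fragment: both ring stereocentres come from C2-symmetric (S,S)-divinylglycol; a hydroxyl-guided cross-metathesis installs the E-enoate, then an acrylate ring-closing metathesis closes the ring.
3. Acid fragment: two successive Wittig olefinations of an α-methyl aldehyde build the 2E,4E-dienoate; the aldehyde comes from acetylide alkylation joining a Roche-ester-derived iodide (C6 centre) and a propylene-oxide-derived alkyne (C11 centre).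
4. Ring order: there is only one ring, the 5,6-dihydro-2H-pyran-2-one, and it is closed inside the lactone fragment before the fragments are joined.

Assumption: the three chiral starting materials are bought as single enantiomers (each is catalogued).

## Route

Step 1
Reactants: 1 acryloyl chloride
Product: 2 tert-butyl acrylate
Conditions: t-BuOH, PhNMe2, Et2O, 0 °C → reflux (trace BHT)
Reagents that add atoms: tert-butanol, CC(C)(C)O
Why: Acylation of tert-butanol by the acid chloride with N,N-dimethylaniline as HCl scavenger (esterification) gives the acid-labile ester that carries the side-chain carboxyl to the end.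

Step 2
Reactants: 3 (3S,4S)-hexa-1,5-diene-3,4-diol
Product: 4 (3S,4S)-4-[(tert-butyldimethylsilyl)oxy]hexa-1,5-dien-3-ol
Conditions: TBSCl (1.0 equiv), imidazole, CH2Cl2/DMF, 0 °C
Reagents that add atoms: TBSCl, CC(C)(C)[Si](C)(C)Cl
Why: Mono-silylation of a C2-symmetric diol can give only one mono-ether because the two hydroxyls are equivalent, the second silylation beside the bulky silyl ether is slow, and both stereocentres are carried over from 3 unchanged.

Step 3
Reactants: 4 (3S,4S)-4-[(tert-butyldimethylsilyl)oxy]hexa-1,5-dien-3-ol; 2 tert-butyl acrylate (3 equiv)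
Product: 5 tert-butyl (2E,4S,5S)-5-[(tert-butyldimethylsilyl)oxy]-4-hydroxyhepta-2,6-dienoate
Conditions: second-generation Grubbs catalyst (H2IMes)(PCy3)Cl2Ru=CHPh (5 mol %), CH2Cl2, 40 °C
Reagents that add atoms: none
Why: Olefin cross-metathesis occurs at the vinyl group beside the free allylic hydroxyl (hydroxyl-assisted and unhindered) while the vinyl group beside the bulky silyl ether reacts much more slowly, and the acrylate partner gives the E-enoate.

Step 4
Reactants: 5 tert-butyl (2E,4S,5S)-5-[(tert-butyldimethylsilyl)oxy]-4-hydroxyhepta-2,6-dienoate; 1 acryloyl chloride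
Product: 6 tert-butyl (2E,4S,5S)-4-(acryloyloxy)-5-[(tert-butyldimethylsilyl)oxy]hepta-2,6-dienoate
Conditions: i-Pr2NEt, CH2Cl2, −20 → 0 °C
Reagents that add atoms: none
Why: O-acylation of the remaining secondary alcohol with the acid chloride places the acrylate on the oxygen that becomes the ring oxygen.

Step 5
Reactants: 6 tert-butyl (2E,4S,5S)-4-(acryloyloxy)-5-[(tert-butyldimethylsilyl)oxy]hepta-2,6-dienoate
Product: 7 tert-butyl (2E)-3-[(2S,3S)-3-[(tert-butyldimethylsilyl)oxy]-6-oxo-3,6-dihydro-2H-pyran-2-yl]prop-2-enoate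
Conditions: second-generation Grubbs catalyst (5 mol %), CH2Cl2 (5 mM), 40 °C
Reagents that add atoms: none
Why: Ring-closing metathesis between the only terminal alkene and the acrylate can give only the six-membered unsaturated lactone (the internal E-enoate is a poor metathesis partner), so ring size and the cis ring alkene follow from connectivity and the two stereocentres are untouched.

Step 6
Reactants: 7 tert-butyl (2E)-3-[(2S,3S)-3-[(tert-butyldimethylsilyl)oxy]-6-oxo-3,6-dihydro-2H-pyran-2-yl]prop-2-enoate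
Product: 8 tert-butyl (2E)-3-[(2S,3S)-3-hydroxy-6-oxo-3,6-dihydro-2H-pyran-2-yl]prop-2-enoate
Conditions: HF·pyridine, pyridine, THF, 0 °C → rt
Reagents that add atoms: none
Why: Fluoride-mediated desilylation under buffered, mildly acidic conditions frees the C5 hydroxyl without the base-induced elimination to a 2-pyranone that basic fluoride sources would risk.

Step 7
Reactants: 9 methyl (S)-3-hydroxy-2-methylpropanoate
Product: 10 methyl (S)-3-(benzyloxy)-2-methylpropanoate
Conditions: BnOC(=NH)CCl3, TfOH (cat.), CH2Cl2/cyclohexane, 0 °C → rt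
Reagents that add atoms: benzyl 2,2,2-trichloroacetimidate, N=C(OCc1ccccc1)C(Cl)(Cl)Cl
Why: Acid-catalysed O-benzylation with the trichloroacetimidate uses no base, so the α-stereocentre of the ester is not epimerised and no β-elimination occurs.

Step 8
Reactants: 10 methyl (S)-3-(benzyloxy)-2-methylpropanoate
Product: 11 (R)-3-(benzyloxy)-2-methylpropan-1-ol
Conditions: LiAlH4, Et2O, 0 °C; then H2O
Reagents that add atoms: none
Why: Hydride reduction of the ester gives the primary alcohol without involving the stereocentre (the descriptor changes to R only through the priority order).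

Step 9
Reactants: 11 (R)-3-(benzyloxy)-2-methylpropan-1-ol
Product: 12 (S)-[(3-iodo-2-methylpropoxy)methyl]benzene
Conditions: I2, PPh3, imidazole, CH2Cl2, 0 °C → rt
Reagents that add atoms: iodine, [I][I]
Why: Appel-type iodination (SN2 at the primary carbon) turns the alcohol into the alkylating agent without touching the stereocentre.

Step 10
Reactants: 13 (S)-2-methyloxirane
Product: 14 (S)-pent-4-yn-2-ol
Conditions: LiC≡CH·H2NCH2CH2NH2, DMSO, 0 °C → rt; then H2O
Reagents that add atoms: lithium acetylide–ethylenediamine complex, [Li]C#C.NCCN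
Why: SN2 epoxide opening by the acetylide at the unsubstituted carbon leaves the S carbinol centre of the epoxide intact.

Step 11
Reactants: 14 (S)-pent-4-yn-2-ol
Product: 15 (S)-tert-butyldimethyl(pent-4-yn-2-yloxy)silane
Conditions: TBSCl, imidazole, CH2Cl2, rt
Reagents that add atoms: TBSCl, CC(C)(C)[Si](C)(C)Cl
Why: Silyl ether formation protects the secondary alcohol for the organolithium, oxidation and olefination steps.

Step 12
Reactants: 15 (S)-tert-butyldimethyl(pent-4-yn-2-yloxy)silane; 12 (S)-[(3-iodo-2-methylpropoxy)methyl]benzene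
Product: 17 tert-butyl{[(2S,7R)-8-(benzyloxy)-7-methyloct-4-yn-2-yl]oxy}dimethylsilane, via lithium acetylide 16 (not isolated)
Conditions: n-BuLi, THF, −78 °C; then 12, DMPU, −78 °C → rt
Reagents that add atoms: n-butyllithium, [Li]CCCC (supplies only the lithium of 16)
Why: Deprotonation of the terminal alkyne and SN2 alkylation of the acetylide by the primary iodide in a dipolar cosolvent joins the two chiral pieces without affecting either stereocentre.

Step 13
Reactants: 17 tert-butyl{[(2S,7R)-8-(benzyloxy)-7-methyloct-4-yn-2-yl]oxy}dimethylsilane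
Product: 18 (2R,7S)-7-[(tert-butyldimethylsilyl)oxy]-2-methyloctan-1-ol
Conditions: H2 (1 atm), Pd/C, EtOAc, rt
Reagents that add atoms: none
Why: Heterogeneous catalytic hydrogenation saturates the alkyne and hydrogenolyses the benzyl ether in one operation while the silyl ether survives in ethyl acetate.

Step 14
Reactants: 18 (2R,7S)-7-[(tert-butyldimethylsilyl)oxy]-2-methyloctan-1-ol
Product: 19 (2R,7S)-7-[(tert-butyldimethylsilyl)oxy]-2-methyloctanal
Conditions: Dess–Martin periodinane, CH2Cl2, 0 °C → rt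
Reagents that add atoms: none
Why: Dess–Martin oxidation gives the α-branched aldehyde under near-neutral conditions that do not epimerise it.

Step 15
Reactants: 19 (2R,7S)-7-[(tert-butyldimethylsilyl)oxy]-2-methyloctanal
Product: 20 (2E,4R,9S)-9-[(tert-butyldimethylsilyl)oxy]-2,4-dimethyldec-2-enal
Conditions: Ph3P=C(CH3)CHO, toluene, 90 °C
Reagents that add atoms: 2-(triphenylphosphoranylidene)propanal, CC(C=O)=P(c1ccccc1)(c1ccccc1)c1ccccc1
Why: Wittig olefination with the stabilised formyl ylide gives the E-trisubstituted enal directly, and the neutral conditions leave the adjacent stereocentre unchanged.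

Step 16
Reactants: 20 (2E,4R,9S)-9-[(tert-butyldimethylsilyl)oxy]-2,4-dimethyldec-2-enal
Product: 21 ethyl (2E,4E,6R,11S)-11-[(tert-butyldimethylsilyl)oxy]-4,6-dimethyldodeca-2,4-dienoate
Conditions: Ph3P=CHCO2Et, CH2Cl2, 40 °C
Reagents that add atoms: ethyl 2-(triphenylphosphoranylidene)acetate, CCOC(=O)C=P(c1ccccc1)(c1ccccc1)c1ccccc1
Why: Wittig olefination of the enal with the stabilised ester ylide gives the 2E alkene and completes the 2E,4E-dienoate.

Step 17
Reactants: 21 ethyl (2E,4E,6R,11S)-11-[(tert-butyldimethylsilyl)oxy]-4,6-dimethyldodeca-2,4-dienoate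
Product: 22 (2E,4E,6R,11S)-11-[(tert-butyldimethylsilyl)oxy]-4,6-dimethyldodeca-2,4-dienoic acid
Conditions: LiOH, THF/MeOH/H2O, rt; then cold 1 M HCl to pH 4
Reagents that add atoms: lithium hydroxide, [Li+].[OH-]
Why: Saponification followed by mild acidification gives the dienoic acid, and the silyl ether and the remote stereocentres are stable to aqueous LiOH.

Step 18
Reactants: 22 (2E,4E,6R,11S)-11-[(tert-butyldimethylsilyl)oxy]-4,6-dimethyldodeca-2,4-dienoic acid; 8 tert-butyl (2E)-3-[(2S,3S)-3-hydroxy-6-oxo-3,6-dihydro-2H-pyran-2-yl]prop-2-enoate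
Product: 24 tert-butyl (2E)-3-[(2S,3S)-3-{[(2E,4E,6R,11S)-11-[(tert-butyldimethylsilyl)oxy]-4,6-dimethyldodeca-2,4-dienoyl]oxy}-6-oxo-3,6-dihydro-2H-pyran-2-yl]prop-2-enoate, via mixed anhydride 23 (not isolated)
Conditions: 2,4,6-Cl3C6H2COCl, Et3N, toluene, rt; then 8, DMAP, 0 °C → rt
Reagents that add atoms: 2,4,6-trichlorobenzoyl chloride, O=C(Cl)c1c(Cl)cc(Cl)cc1Cl (its aroyl group is in 23 only)
Why: Yamaguchi esterification, in which DMAP turns the mixed anhydride into an acylpyridinium that acylates the secondary allylic alcohol on oxygen with retention at C5, joins the two fragments.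

Step 19
Reactants: 24 tert-butyl (2E)-3-[(2S,3S)-3-{[(2E,4E,6R,11S)-11-[(tert-butyldimethylsilyl)oxy]-4,6-dimethyldodeca-2,4-dienoyl]oxy}-6-oxo-3,6-dihydro-2H-pyran-2-yl]prop-2-enoate
Product: 25 (2E)-3-[(2S,3S)-3-{[(2E,4E,6R,11S)-11-hydroxy-4,6-dimethyldodeca-2,4-dienoyl]oxy}-6-oxo-3,6-dihydro-2H-pyran-2-yl]prop-2-enoic acid (CNP0107712.2)
Conditions: TFA/H2O (9:1), 0 °C → rt
Reagents that add atoms: none
Why: Acidolysis cleaves the tert-butyl ester and hydrolyses the silyl ether in one operation, while the lactone, the allylic dienoate ester and all four stereocentres are acid-stable and no base touches the elimination-prone pyranone.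

## Compound list

1 | acryloyl chloride | C=CC(=O)Cl | starting material
2 | tert-butyl acrylate | C=CC(=O)OC(C)(C)C | intermediate
3 | (3S,4S)-hexa-1,5-diene-3,4-diol | C=C[C@H](O)[C@@H](O)C=C | starting material
4 | (3S,4S)-4-[(tert-butyldimethylsilyl)oxy]hexa-1,5-dien-3-ol | C=C[C@H](O)[C@@H](O[Si](C)(C)C(C)(C)C)C=C | intermediate
5 | tert-butyl (2E,4S,5S)-5-[(tert-butyldimethylsilyl)oxy]-4-hydroxyhepta-2,6-dienoate | CC(C)(C)OC(=O)/C=C/[C@H](O)[C@@H](O[Si](C)(C)C(C)(C)C)C=C | intermediate
6 | tert-butyl (2E,4S,5S)-4-(acryloyloxy)-5-[(tert-butyldimethylsilyl)oxy]hepta-2,6-dienoate | CC(C)(C)OC(=O)/C=C/[C@H](OC(=O)C=C)[C@@H](O[Si](C)(C)C(C)(C)C)C=C | intermediate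
7 | tert-butyl (2E)-3-[(2S,3S)-3-[(tert-butyldimethylsilyl)oxy]-6-oxo-3,6-dihydro-2H-pyran-2-yl]prop-2-enoate | CC(C)(C)[Si](C)(C)O[C@H]1C=CC(=O)O[C@H]1/C=C/C(=O)OC(C)(C)C | intermediate
8 | tert-butyl (2E)-3-[(2S,3S)-3-hydroxy-6-oxo-3,6-dihydro-2H-pyran-2-yl]prop-2-enoate | O[C@H]1C=CC(=O)O[C@H]1/C=C/C(=O)OC(C)(C)C | intermediate
9 | methyl (S)-3-hydroxy-2-methylpropanoate | COC(=O)[C@@H](C)CO | starting material
10 | methyl (S)-3-(benzyloxy)-2-methylpropanoate | COC(=O)[C@@H](C)COCc1ccccc1 | intermediate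
11 | (R)-3-(benzyloxy)-2-methylpropan-1-ol | OC[C@@H](C)COCc1ccccc1 | intermediate
12 | (S)-[(3-iodo-2-methylpropoxy)methyl]benzene | IC[C@@H](C)COCc1ccccc1 | intermediate
13 | (S)-2-methyloxirane | C[C@H]1CO1 | starting material
14 | (S)-pent-4-yn-2-ol | C#CC[C@H](C)O | intermediate
15 | (S)-tert-butyldimethyl(pent-4-yn-2-yloxy)silane | C#CC[C@H](C)O[Si](C)(C)C(C)(C)C | intermediate
16 | lithium (S)-4-[(tert-butyldimethylsilyl)oxy]pent-1-yn-1-ide | [Li]C#CC[C@H](C)O[Si](C)(C)C(C)(C)C | intermediate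
17 | tert-butyl{[(2S,7R)-8-(benzyloxy)-7-methyloct-4-yn-2-yl]oxy}dimethylsilane | c1ccccc1COC[C@H](C)CC#CC[C@H](C)O[Si](C)(C)C(C)(C)C | intermediate
18 | (2R,7S)-7-[(tert-butyldimethylsilyl)oxy]-2-methyloctan-1-ol | OC[C@H](C)CCCC[C@H](C)O[Si](C)(C)C(C)(C)C | intermediate
19 | (2R,7S)-7-[(tert-butyldimethylsilyl)oxy]-2-methyloctanal | O=C[C@H](C)CCCC[C@H](C)O[Si](C)(C)C(C)(C)C | intermediate
20 | (2E,4R,9S)-9-[(tert-butyldimethylsilyl)oxy]-2,4-dimethyldec-2-enal | CC(/C=O)=C\[C@H](C)CCCC[C@H](C)O[Si](C)(C)C(C)(C)C | intermediate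
21 | ethyl (2E,4E,6R,11S)-11-[(tert-butyldimethylsilyl)oxy]-4,6-dimethyldodeca-2,4-dienoate | CC(/C=C/C(=O)OCC)=C\[C@H](C)CCCC[C@H](C)O[Si](C)(C)C(C)(C)C | intermediate
22 | (2E,4E,6R,11S)-11-[(tert-butyldimethylsilyl)oxy]-4,6-dimethyldodeca-2,4-dienoic acid | CC(/C=C/C(=O)O)=C\[C@H](C)CCCC[C@H](C)O[Si](C)(C)C(C)(C)C | intermediate
23 | (2E,4E,6R,11S)-11-[(tert-butyldimethylsilyl)oxy]-4,6-dimethyldodeca-2,4-dienoic 2,4,6-trichlorobenzoic anhydride | CC(/C=C/C(=O)OC(=O)c1c(Cl)cc(Cl)cc1Cl)=C\[C@H](C)CCCC[C@H](C)O[Si](C)(C)C(C)(C)C | intermediate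
24 | tert-butyl (2E)-3-[(2S,3S)-3-{[(2E,4E,6R,11S)-11-[(tert-butyldimethylsilyl)oxy]-4,6-dimethyldodeca-2,4-dienoyl]oxy}-6-oxo-3,6-dihydro-2H-pyran-2-yl]prop-2-enoate | CC(/C=C/C(=O)O[C@H]1C=CC(=O)O[C@H]1/C=C/C(=O)OC(C)(C)C)=C\[C@H](C)CCCC[C@H](C)O[Si](C)(C)C(C)(C)C | intermediate
25 | (2E)-3-[(2S,3S)-3-{[(2E,4E,6R,11S)-11-hydroxy-4,6-dimethyldodeca-2,4-dienoyl]oxy}-6-oxo-3,6-dihydro-2H-pyran-2-yl]prop-2-enoic acid | CC(/C=C/C(=O)O[C@H]1C=CC(=O)O[C@H]1/C=C/C(=O)O)=C\[C@H](C)CCCC[C@H](C)O | target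

## Totals and risk

Total step count: 19.
Longest linear sequence: 11 steps (7, 8, 9, 12, 13, 14, 15, 16, 17, 18, 19). The lactone branch contributes 7 steps to the end (1, 3, 4, 5, 6, 18, 19) and the alkyne branch 10 (10, 11, 12 to 19).

Steps most likely to fail:

Step 3 (site-selective cross-metathesis). If the catalyst does not discriminate between the two vinyl groups, the enoate is built by hydroxyl-directed oxidation instead. The fallback sets out from 4. VO(acac)2 with t-BuOOH (CH2Cl2, 0 °C) epoxidises only the alkene of the free allylic alcohol and gives (1S,2S)-2-[(tert-butyldimethylsilyl)oxy]-1-(oxiran-2-yl)but-3-en-1-ol F1 (both epoxide epimers serve). Acylation with 1 and i-Pr2NEt gives (1S,2S)-2-[(tert-butyldimethylsilyl)oxy]-1-(oxiran-2-yl)but-3-en-1-yl prop-2-enoate F2. H5IO6 in THF/Et2O cleaves the epoxide, with loss of formaldehyde, to (2R,3S)-3-[(tert-butyldimethylsilyl)oxy]-1-oxopent-4-en-2-yl prop-2-enoate F3. Wittig olefination with tert-butyl 2-(triphenylphosphoranylidene)acetate (CH2Cl2, 0 °C) then gives 6, where the route is rejoined; steps 3 and 4 are replaced.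

Step 12 (acetylide alkylation of a β-branched iodide). If substitution is slow or elimination competes, the chain is assembled by sp3–sp3 coupling and cross-metathesis. The fallback sets out from 12. Allylmagnesium bromide with catalytic Li2CuCl4 (THF, −20 °C) gives (R)-{[(2-methylhex-5-en-1-yl)oxy]methyl}benzene F4. Cross-metathesis with purchased (S)-but-3-en-2-ol (second-generation Grubbs catalyst, CH2Cl2, 40 °C) gives (2S,3E,7R)-8-(benzyloxy)-7-methyloct-3-en-2-ol F5. TBSCl/imidazole gives {[(2S,3E,7R)-8-(benzyloxy)-7-methyloct-3-en-2-yl]oxy}(tert-butyl)dimethylsilane F6. H2, Pd/C in EtOAc saturates the alkene and removes the benzyl group to give 18, where the route is rejoined; steps 10 to 13 are replaced.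

Step 18 (esterification of the base-sensitive pyranol). If 8 eliminates to a 2-pyranone or acylates poorly, the ester bond is made before the ring. The fallback sets out from 6. HF·pyridine (THF, 0 °C, kept cold to suppress acrylate migration) gives tert-butyl (2E,4S,5S)-4-(acryloyloxy)-5-hydroxyhepta-2,6-dienoate F7. Yamaguchi esterification with 22 through 23 gives tert-butyl (2E,4S,5S)-4-(acryloyloxy)-5-{[(2E,4E,6R,11S)-11-[(tert-butyldimethylsilyl)oxy]-4,6-dimethyldodeca-2,4-dienoyl]oxy}hepta-2,6-dienoate F8. Ring-closing metathesis (second-generation Grubbs catalyst, CH2Cl2, 40 °C) between the acrylate and the terminal vinyl group closes the lactone and gives 24, where the route is rejoined; steps 5, 6 and 18 are replaced.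

## Further compounds

F1 | step 3 | (1S,2S)-2-[(tert-butyldimethylsilyl)oxy]-1-(oxiran-2-yl)but-3-en-1-ol | C1OC1[C@H](O)[C@@H](O[Si](C)(C)C(C)(C)C)C=C
F2 | step 3 | (1S,2S)-2-[(tert-butyldimethylsilyl)oxy]-1-(oxiran-2-yl)but-3-en-1-yl prop-2-enoate | C1OC1[C@H](OC(=O)C=C)[C@@H](O[Si](C)(C)C(C)(C)C)C=C
F3 | step 3 | (2R,3S)-3-[(tert-butyldimethylsilyl)oxy]-1-oxopent-4-en-2-yl prop-2-enoate | O=C[C@H](OC(=O)C=C)[C@@H](O[Si](C)(C)C(C)(C)C)C=C
F4 | step 12 | (R)-{[(2-methylhex-5-en-1-yl)oxy]methyl}benzene | C=CCC[C@@H](C)COCc1ccccc1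
F5 | step 12 | (2S,3E,7R)-8-(benzyloxy)-7-methyloct-3-en-2-ol | C[C@H](O)/C=C/CC[C@@H](C)COCc1ccccc1
F6 | step 12 | {[(2S,3E,7R)-8-(benzyloxy)-7-methyloct-3-en-2-yl]oxy}(tert-butyl)dimethylsilane | C[C@H](O[Si](C)(C)C(C)(C)C)/C=C/CC[C@@H](C)COCc1ccccc1
F7 | step 18 | tert-butyl (2E,4S,5S)-4-(acryloyloxy)-5-hydroxyhepta-2,6-dienoate | CC(C)(C)OC(=O)/C=C/[C@H](OC(=O)C=C)[C@@H](O)C=C
F8 | step 18 | tert-butyl (2E,4S,5S)-4-(acryloyloxy)-5-{[(2E,4E,6R,11S)-11-[(tert-butyldimethylsilyl)oxy]-4,6-dimethyldodeca-2,4-dienoyl]oxy}hepta-2,6-dienoate | CC(C)(C)OC(=O)/C=C/[C@H](OC(=O)C=C)[C@@H](OC(=O)/C=C/C(C)=C/[C@H](C)CCCC[C@H](C)O[Si](C)(C)C(C)(C)C)C=C
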